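**Plan**

1. Numbering: C1–C10 are rings A and B (C4 = C(CH3)2–O, C10 = methyl-bearing ring-fusion carbon); C11 = CH2 on C9; C12 = CH2 on C8; C13 = C(CH3) next to C12; C14 = ketone; C15 = C(CH3) next to C11; C16 = carbon joined to C8, C15, C17 (OCH2) and C19; C18 = butenolide C=O; C19 = its α-carbon; C20 = CH= on C13.
2. Last cuts: the C19=C20 alkene goes back to a β-hydroxy lactone, then the C19–C20 and C8–C16 bonds are cut together. This opens the cyclopentane and the bicyclo[2.2.2]octane to a cycloheptanone that carries a formyl group on C13 and a butenolide on C15 (cis) and is fused to a ring B with a C7=C8 alkene.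
3. Enabling feature: C16 is the β-carbon of the butenolide and lies 1,5 to C8; C19, α to the lactone carbonyl, lies 1,6 to the formyl carbon C20. A tertiary radical made at C8 by hydrogen-atom transfer to C7 closes the five-membered ring on C16 and leaves an enolate at C19 that closes the bicyclooctane on C20, joining the quaternary carbons C8 and C16 (next to quaternary C15) in one operation.
4. Earlier cuts: ring A at C1=C2 (metathesis) and C4 (methyl addition to an ester); the butenolide at C16=C19 (Wittig); the C13 and C15 methyl groups and the C15–C16 bond (enolate chemistry); ring B at C5–C6 and C9–C10 (Diels–Alder); the seven-membered ring at C8=C9 (enyne metathesis).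
5. Forward order: seven-membered ring → ring B → C4 carbinol and C15/C13 substituents → oxidation levels, ring A, butenolide → cyclopentane and bicyclo[2.2.2]octane together → C19=C20.
6. Stereochemistry: C5, C9 and C10 come from one catalytic enantioselective endo Diels–Alder reaction of an (E)-dienophile; C15 and C13 are set by methylations directed by C10 and by the C15 acyl group; C8 and C16 follow from the ring geometry of the key step.

Key step: step 14

Remark: β is the face of the C10 methyl group; "cis/trans to C10" at C13 and C15 refers to the faces of the seven-membered ring, the C9–C10 bond marking one of them.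
Remark: C13 and C15 are enolizable up to step 7, so the intermediates before that step are carried as mixtures at these centres and drawn without configuration there.
Assumption: the (S)-configured oxazaborolidinium catalyst is taken to deliver the enantiomer shown; if the sense of induction were the opposite, its mirror image would be used.

Step 1
Reactants: 1 ethyl 3-oxohept-6-enoate; 2 propargyl bromide
Product: 3 ethyl 3-oxo-2-(prop-2-yn-1-yl)hept-6-enoate
Conditions: K2CO3 (1.5 equiv), 2 (1.05 equiv), acetone, 50 °C
Reagents that add atoms: propargyl bromide (compound 2), C#CCBr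
Why: C-alkylation of the β-keto ester enolate with a reactive propargylic halide should stop at mono-alkylation and places the future C12, C8 and C7 on C13; the new centre is enolizable and of no consequence.

Step 2
Reactants: 3 ethyl 3-oxo-2-(prop-2-yn-1-yl)hept-6-enoate
Product: 4 ethyl 2-oxo-6-vinylcyclohept-5-ene-1-carboxylate
Conditions: second-generation Grubbs catalyst (5 mol%), ethylene (1 atm), CH2Cl2 (0.01 M), 40 °C
Reagents that add atoms: none
Why: Ring-closing enyne metathesis in the exo mode should form the seven-membered ring and leave the 1-vinylcycloheptene diene (C6=C7–C8=C9), ethylene keeping the catalyst carbene in its methylidene form and suppressing oligomers.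

Step 3
Reactants: 4 ethyl 2-oxo-6-vinylcyclohept-5-ene-1-carboxylate; 5 ethyl (E)-3-methyl-4-oxobut-2-enoate
Product: 6 Diels–Alder adduct (bicyclic aldehyde diester)
Conditions: 5 (1.5 equiv), (S)-B-(o-tolyl)oxazaborolidine from α,α-diphenylprolinol protonated with HNTf2 (20 mol%), CH2Cl2, −78 to −20 °C
Reagents that add atoms: ethyl (E)-3-methyl-4-oxobut-2-enoate (compound 5), CCOC(=O)/C=C(\C)C=O
Why: Lewis-acid-catalysed Diels–Alder reaction: the boron-bound formyl group makes C5 the electrophilic terminus, so the unsubstituted diene terminus C6 bonds to C5 and the ring terminus C9 to C10; the formyl group is endo, which puts the new C9–H cis to the C10 methyl group; the (E)-geometry of 5 becomes the trans relation of formyl (α on C10) and ester (β on C5); the chiral catalyst selects the enantioface.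

Step 4
Reactants: 6 Diels–Alder adduct
Product: 7 C10-vinyl diester
Conditions: Ph3PCH3Br (2.6 equiv), KOtBu (2.5 equiv), THF, 0 °C to rt; aqueous NH4Cl
Reagents that add atoms: methyltriphenylphosphonium bromide, C[P+](c1ccccc1)(c1ccccc1)c1ccccc1.[Br-]
Why: Wittig methylenation of the hindered, non-enolizable aldehyde; the first equivalent of ylide only deprotonates the β-keto ester, whose enolate does not react, and both ester groups are untouched.

Step 5
Reactants: 7 C10-vinyl diester
Product: 9 C4 dimethyl carbinol, via lithium enolate 8 (not isolated)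
Conditions: MeLi (5 equiv), THF, −78 to 0 °C; aqueous NH4Cl
Reagents that add atoms: methyllithium, [Li]C
Why: Double addition of an organolithium to an ester: the first equivalent turns the β-keto ester into enolate 8, which shields the ring ketone and the C13 ester, so only the C5 ester should be converted into the C(CH3)2OH group.

Step 6
Reactants: 9 C4 dimethyl carbinol; 10 methyl 2-((tert-butyldimethylsilyl)oxy)acetate
Product: 12 C15-acylated diketo ester, via trilithium salt 11 (not isolated)
Conditions: LiN(iPr)2 (4.2 equiv), THF, −78 to 0 °C; then 10 (1.2 equiv), −78 to 0 °C; aqueous NH4Cl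
Reagents that add atoms: methyl 2-((tert-butyldimethylsilyl)oxy)acetate (compound 10), COC(=O)CO[Si](C)(C)C(C)(C)C
Why: β-Keto ester dianion chemistry (Huckin–Weiler): after the hydroxyl group and C13–H, the third equivalent of base removes a C15 proton, and this most basic carbanion of 11 alone attacks ester 10 (Claisen acylation at the γ-carbon); the new C15 centre is enolized.

Step 7
Reactants: 12 C15-acylated diketo ester
Product: 14 bis-methylated diketo ester, via C15-methyl diketo ester 13 (not isolated)
Conditions: MeI (6 equiv), K2CO3 (4 equiv), acetone, 25 to 45 °C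
Reagents that add atoms: iodomethane, CI
Why: Double C-methylation of 1,3-dicarbonyl enolates: the more acidic C15–H should react first, methyl iodide entering on the face away from the C10 quaternary carbon, and C13 is then methylated anti to the new C15 acyl group, so both methyl groups end up trans to C10 and the acyl and ester groups cis to C10.

Step 8
Reactants: 14 bis-methylated diketo ester
Product: 15 tetraol
Conditions: LiAlH4 (6 equiv), THF, 0 °C to reflux; Fieser work-up
Reagents that add atoms: none
Why: Exhaustive hydride reduction: the neopentyl ester cannot be reduced beside two ketones, so all three carbonyl groups are taken to the alcohol level (the carbinol epimers converge in step 9), while alkenes, silyl ether and tertiary alcohol are inert.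

Step 9
Reactants: 15 tetraol
Product: 16 keto aldehyde diketone
Conditions: Dess–Martin periodinane (5 equiv), NaHCO3, CH2Cl2, rt
Reagents that add atoms: none
Why: Dess–Martin oxidation should turn the primary alcohol into the C20 aldehyde and both secondary alcohols back into the C14 and C16 ketones under buffered conditions that do not cleave the non-enolizable 1,3-dicarbonyl arrays; the tertiary alcohol cannot react.

Step 10
Reactants: 16 keto aldehyde diketone; 17 acryloyl chloride
Product: 18 C4 acrylate
Conditions: 17 (3 equiv), iPr2NEt (4 equiv), DMAP (0.2 equiv), CH2Cl2, 0 to 40 °C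
Reagents that add atoms: acryloyl chloride (compound 17), C=CC(=O)Cl
Why: DMAP-catalysed acylation of the only hydroxyl group; with C13 and C15 quaternary no enolizable 1,3-dicarbonyl unit is left to compete for the acid chloride.

Step 11
Reactants: 18 C4 acrylate
Product: 19 ring A lactone
Conditions: second-generation Hoveyda–Grubbs catalyst (10 mol%), toluene (0.005 M), 80 °C
Reagents that add atoms: none
Why: Ring-closing metathesis of the acrylate with the C10 vinyl group should give the seven-membered α,β-unsaturated lactone (cis alkene by ring size); the trisubstituted C7=C8 alkene does not take part.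

Step 12
Reactants: 19 ring A lactone
Product: 20 hydroxy ketone
Conditions: HF·pyridine, pyridine/THF, 0 °C to rt
Reagents that add atoms: none
Why: Buffered fluoride desilylation frees the primary alcohol next to the C16 ketone without exposing the β-keto aldehyde and the 1,3-diketone to base.

Step 13
Reactants: 20 hydroxy ketone; 21 (triphenylphosphoranylidene)ketene
Product: 23 butenolide keto aldehyde, via acyl ylide 22 (not isolated)
Conditions: 21 (1.3 equiv), toluene, 90 °C
Reagents that add atoms: (triphenylphosphoranylidene)ketene (compound 21), O=C=C=P(c1ccccc1)(c1ccccc1)c1ccccc1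
Why: Bestmann's ketenylidene phosphorane: the alcohol adds to give acyl ylide 22, which closes by intramolecular Wittig reaction on the adjacent C16 ketone to the 4-substituted butenolide; the neopentyl aldehyde is too remote for a ring-forming olefination.

Step 14
Reactants: 23 butenolide keto aldehyde
Product: 27 cage aldol, via C8 radical 24 (not isolated), via C19 radical 25 (not isolated), via lactone enolate 26 (not isolated)
Conditions: Fe(acac)3 (0.3 equiv), PhSiH3 (3 equiv), EtOH/ethylene glycol 5:1 (0.02 M), argon, 60 °C
Reagents that add atoms: none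
Why: Hydrogen-atom transfer from the iron hydride formed from Fe(acac)3 and PhSiH3 to C7 of the C7=C8 alkene gives tertiary radical 24, which adds to C16, the β-carbon of the butenolide; the α-lactone radical 25 is reduced by divalent iron to enolate 26, which adds to the C20 aldehyde. The closest known reaction type is the iron-hydride-initiated Giese reaction run as a radical–polar crossover annulation with an intramolecular aldol termination. The cyclopentane C8–C9–C11–C15–C16 closes 5-exo-trig across the seven-membered ring (a bicyclo[3.2.1]octane results), and the cyclohexane C13–C14–C15–C16–C19–C20 then closes 6-exo-trig in the aldol, which completes the bicyclo[2.2.2]octane. At C8 and C16 the two-atom tether C9–C11, axial on the α-face of ring B, allows only a cis ring fusion, so C16 bonds to the α-face of C8 and C12 ends up β; at C16 the rotamer that eclipses C16=C19 with the C14 carbonyl carbon and keeps the C17 methylene away from it should be attacked, which holds C19 above C13, and the cis relation of formyl and butenolide from step 7 leaves one way to close; the C19 and C20 centres disappear in step 15. The step needs hydrogen-atom transfer to the electron-rich trisubstituted alkene in the presence of two electron-poor lactone alkenes, which the polarity of the iron hydride secures, and an aldol that outruns protonation of 26, which the fixed proximity of C19 and C20 in the bicyclo[3.2.1]octane should secure.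

Step 15
Reactants: 27 cage aldol
Product: 29 andilesin B, via mesylate 28 (not isolated)
Conditions: MsCl (3 equiv), Et3N (5 equiv), CH2Cl2, 0 °C; then DBU (5 equiv), 25 to 40 °C
Reagents that add atoms: none
Why: Mesylation of the C20 carbinol and E1cB elimination through the lactone enolate at C19 should give the conjugated C19=C20 bond in a two-carbon bridge of the bicyclooctane (no bridgehead alkene), both carbinol epimers converging.

**Compound list**

1 | ethyl 3-oxohept-6-enoate | C=CCCC(=O)CC(=O)OCC | starting material
2 | propargyl bromide (3-bromoprop-1-yne) | C#CCBr | starting material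
3 | ethyl 3-oxo-2-(prop-2-yn-1-yl)hept-6-enoate (racemic, enolizable centre) | C=CCCC(=O)C(CC#C)C(=O)OCC | intermediate
4 | ethyl 2-oxo-6-vinylcyclohept-5-ene-1-carboxylate (enolizable at C13) | CCOC(=O)C1CC(C=C)=CCCC1=O | intermediate
5 | ethyl (E)-3-methyl-4-oxobut-2-enoate | CCOC(=O)/C=C(\C)C=O | starting material
6 | Diels–Alder adduct: cyclohexene ring B (C7=C8) fused at C8–C9 to the cycloheptanone; C10 with β-CH3 and α-CHO; C5 with β-CO2Et and α-H; C9–H β; C13–CO2Et as epimer mixture | O=C[C@@]1(C)[C@H](C(=O)OCC)CC=C2CC(C(=O)OCC)C(=O)CC[C@@H]12 | intermediate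
7 | C10-vinyl diester: 6 with CH=CH2 in place of CHO | C=C[C@@]1(C)[C@H](C(=O)OCC)CC=C2CC(C(=O)OCC)C(=O)CC[C@@H]12 | intermediate
8 | lithium enolate of 7 at C13=C14–O (not isolated) | C=C[C@@]1(C)[C@H](C(=O)OCC)CC=C2CC(C(=O)OCC)=C([O-])CC[C@@H]12.[Li+] | intermediate
9 | C4 dimethyl carbinol: 7 with β-C(CH3)2OH on C5 in place of CO2Et | C=C[C@@]1(C)[C@H](C(C)(C)O)CC=C2CC(C(=O)OCC)C(=O)CC[C@@H]12 | intermediate
10 | methyl 2-((tert-butyldimethylsilyl)oxy)acetate | COC(=O)CO[Si](C)(C)C(C)(C)C | starting material
11 | trilithium salt of 9: alkoxide, C13=C14 enolate, C15 carbanion (not isolated) | C=C[C@@]1(C)[C@H](C(C)(C)[O-])CC=C2CC(C(=O)OCC)=C([O-])[CH-]C[C@@H]12.[Li+].[Li+].[Li+] | intermediate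
12 | C15-acylated diketo ester: 9 with C(=O)CH2OSi(tBu)Me2 on C15; C13 and C15 enolized, not defined | C=C[C@@]1(C)[C@H](C(C)(C)O)CC=C2CC(C(=O)OCC)C(=O)C(C(=O)CO[Si](C)(C)C(C)(C)C)C[C@@H]12 | intermediate
13 | C15-methyl diketo ester: C15 quaternary, CH3 trans to C10, acyl cis to C10; C13 not defined (not isolated) | C=C[C@@]1(C)[C@H](C(C)(C)O)CC=C2CC(C(=O)OCC)C(=O)[C@@](C)(C(=O)CO[Si](C)(C)C(C)(C)C)C[C@@H]12 | intermediate
14 | bis-methylated diketo ester: C13 CH3 cis to the C15 CH3, CO2Et cis to the C15 acyl group | C=C[C@@]1(C)[C@H](C(C)(C)O)CC=C2C[C@@](C)(C(=O)OCC)C(=O)[C@@](C)(C(=O)CO[Si](C)(C)C(C)(C)C)C[C@@H]12 | intermediate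
15 | tetraol: C13–CH2OH, C14–OH and C16–OH (carbinol epimers), C4–OH; silyl ether kept | C=C[C@@]1(C)[C@H](C(C)(C)O)CC=C2C[C@@](C)(CO)C(O)[C@@](C)(C(O)CO[Si](C)(C)C(C)(C)C)C[C@@H]12 | intermediate
16 | keto aldehyde diketone: C13–CHO, C14 and C16 ketones, C4–OH | C=C[C@@]1(C)[C@H](C(C)(C)O)CC=C2C[C@@](C)(C=O)C(=O)[C@@](C)(C(=O)CO[Si](C)(C)C(C)(C)C)C[C@@H]12 | intermediate
17 | acryloyl chloride | C=CC(=O)Cl | starting material
18 | C4 acrylate of 16 | C=C[C@@]1(C)[C@H](C(C)(C)OC(=O)C=C)CC=C2C[C@@](C)(C=O)C(=O)[C@@](C)(C(=O)CO[Si](C)(C)C(C)(C)C)C[C@@H]12 | intermediate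
19 | ring A lactone: seven-membered α,β-unsaturated lactone (C1=C2 cis) trans-fused to ring B; silyl ether kept | CC1(C)OC(=O)C=C[C@@]2(C)[C@H]1CC=C3C[C@@](C)(C=O)C(=O)[C@@](C)(C(=O)CO[Si](C)(C)C(C)(C)C)C[C@@H]23 | intermediate
20 | hydroxy ketone: 19 with free C17–OH | CC1(C)OC(=O)C=C[C@@]2(C)[C@H]1CC=C3C[C@@](C)(C=O)C(=O)[C@@](C)(C(=O)CO)C[C@@H]23 | intermediate
21 | (triphenylphosphoranylidene)ketene | O=C=C=P(c1ccccc1)(c1ccccc1)c1ccccc1 | starting material
22 | acyl ylide: (triphenylphosphoranylidene)acetate of 20 (not isolated) | CC1(C)OC(=O)C=C[C@@]2(C)[C@H]1CC=C3C[C@@](C)(C=O)C(=O)[C@@](C)(C(=O)COC(=O)C=P(c4ccccc4)(c4ccccc4)c4ccccc4)C[C@@H]23 | intermediate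
23 | butenolide keto aldehyde: C15 carries CH3 (trans to C10) and 5-oxo-2,5-dihydrofuran-3-yl (cis to C10); C13 carries CH3 and CHO (CHO cis to the butenolide); C7=C8 | CC1(C)OC(=O)C=C[C@@]2(C)[C@H]1CC=C3C[C@@](C)(C=O)C(=O)[C@@](C)(C4=CC(=O)OC4)C[C@@H]23 | intermediate
24 | C8 tertiary radical after hydrogen transfer to C7 (not isolated) | CC1(C)OC(=O)C=C[C@@]2(C)[C@H]1CC[C]3C[C@@](C)(C=O)C(=O)[C@@](C)(C4=CC(=O)OC4)C[C@@H]23 | intermediate
25 | C19 radical: spiro lactone with the C8–C16 bond formed, C16 on the α-face of C8 (not isolated) | CC1(C)OC(=O)C=C[C@@]2(C)[C@H]1CC[C@]35C[C@@](C)(C=O)C(=O)[C@](C)(C[C@@H]23)[C@@]56[CH]C(=O)OC6 | intermediate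
26 | lactone enolate from 25, iron-bound, drawn as the anion (not isolated) | CC1(C)OC(=O)C=C[C@@]2(C)[C@H]1CC[C@]35C[C@@](C)(C=O)C(=O)[C@](C)(C[C@@H]23)[C@@]56C=C([O-])OC6 | intermediate
27 | cage aldol: full ring system of the target with C20–OH and C19–H (carbinol epimers converge) | CC1(C)OC(=O)C=C[C@@]2(C)[C@H]1CC[C@@]13C[C@@]4(C)C(O)C5C(=O)OC[C@]51[C@@](C)(C[C@@H]23)C4=O | intermediate
28 | C20 mesylate of 27 (not isolated) | CC1(C)OC(=O)C=C[C@@]2(C)[C@H]1CC[C@@]13C[C@@]4(C)C(OS(C)(=O)=O)C5C(=O)OC[C@]51[C@@](C)(C[C@@H]23)C4=O | intermediate
29 | andilesin B | CC1(C)OC(=O)C=C[C@@]2(C)[C@H]1CC[C@@]13C[C@@]4(C)C=C5C(=O)OC[C@]51[C@@](C)(C[C@@H]23)C4=O | target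

Total step count: 15. Longest linear sequence: 15 steps (from 1).

**Steps most likely to fail**

Step 14. Process at risk: protonation of enolate 26 (or silane reduction of the C20 aldehyde) before the aldol closure, so that only the C8–C16 bond forms. Fallback: the two bond formations are separated. Setting out from 23, the radical cyclization is run reductively on purpose (Mn(dpm)3, PhSiH3, tert-butyl hydroperoxide, isopropanol, 25 °C) to give the spiro lactone keto aldehyde F1. Its lactone α-methylene C19 is then deprotonated with LiN(SiMe3)2 (THF, −78 °C) for a separate intramolecular aldol addition to C20. This gives 27, and the route continues with step 15.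

Step 7. Process at risk: approach of methyl iodide to the C15 enolate from the face that carries C10 (reversed facial selectivity), which would give the C15 epimer that cannot close in step 14. Fallback: the order in which the two groups reach C15 is reversed, so that the acyl group is the last to enter. Setting out from 9, the trilithium salt (LiN(iPr)2, 3.2 equiv, THF) is methylated at C15 with one equivalent of MeI to give the C15-methyl β-keto ester F2. F2 is deprotonated in the same way and acylated at C15 with 2-((tert-butyldimethylsilyl)oxy)-N-methoxy-N-methylacetamide; the amide stops at the tetrahedral adduct, so the quaternary 1,3-diketone is not cleaved. This gives 13, which is methylated at C13 with MeI and K2CO3 as in step 7 to reach 14.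

Step 3. Process at risk: binding of the enolic β-keto ester of the diene to the boron Lewis acid, which would slow the cycloaddition and erode endo and enantioface selectivity. Fallback: the β-keto ester is masked during the cycloaddition. Setting out from 4, O-acetylation (Ac2O, Et3N, DMAP, CH2Cl2) gives the enol acetate diene F3. The catalytic Diels–Alder reaction with 5 under the conditions of step 3 gives the enol acetate adduct F4. Ethanolysis of the enol acetate (K2CO3, EtOH, 0 °C) returns 6.

**Further compounds**

F1 | step 14 | spiro lactone keto aldehyde (C8–C16 bond formed, C19 as CH2, C20 aldehyde kept) | CC1(C)OC(=O)C=C[C@@]2(C)[C@H]1CC[C@]35C[C@@](C)(C=O)C(=O)[C@](C)(C[C@@H]23)[C@@]56CC(=O)OC6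
F2 | step 7 | C15-methyl β-keto ester (9 with CH3 on C15; C13 and C15 not defined) | C=C[C@@]1(C)[C@H](C(C)(C)O)CC=C2CC(C(=O)OCC)C(=O)C(C)C[C@@H]12
F3 | step 3 | enol acetate diene: ethyl 2-acetoxy-6-vinylcyclohepta-1,5-diene-1-carboxylate | CCOC(=O)C1=C(OC(C)=O)CCC=C(C=C)C1
F4 | step 3 | enol acetate adduct: 6 with C13=C14–OAc in place of the β-keto ester | O=C[C@@]1(C)[C@H](C(=O)OCC)CC=C2CC(C(=O)OCC)=C(OC(C)=O)CC[C@@H]12
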